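| setting | maple | oak | delta | epsilon |
|---|---|---|---|---|
| starting material | 0.050 M (fed, over 4.0 h) | 0.050 M (fed, over 4.0 h) | 0.050 M (fed, over 4.0 h) | 0.050 M (fed, over 4.0 h) |
| protic impurity | 0.025 M | 0.038 M | 0.0500 M | 0.0500 M |
| catalyst | 0.44 mM | 0.44 mM | 0.44 mM | 0.44 mM |
| temperature | 65 °C | 80 °C | 70 °C | 90 °C |
| remark | run made earlier | run made earlier |  |  |
| time |  |  | 4.0 h | 4.0 h |

- maple (time / h: target / %, isomer of the product / %): 0.417: 0.5, 0.2; 0.667: 0, 0; 1.00: 0, 0.4; 2.00: 2.5, 0.6; 3.00: 5.9, 0; 5.00: 15.4, 2.5
- oak (time / h: target / %, isomer of the product / %): 0.500: 1.0, 0.8; 1.00: 1.4, 0; 1.50: 3.2, 0.3; 2.00: 2.7, 0; 2.50: 7.5, 1.0; 3.00: 7.1, 2.0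

(readings scatter by 1 percentage point)

- the earlier runs were read with a standard deviation of 1 percentage point
- in a conversion other conformer counts as not yet reacted
- percentages count the whole charge, also what has not yet gone in

1. which flask leads in share of target in all that became target or isomer of the product ("all alike" within 1.5 percentage points) (delta / epsilon / all alike)
2. share of target in all that became target or isomer of the product, delta
3. share of target in all that became target or isomer of the product, epsilon

0.152 is the number I start from: the isomer of the product made per target, summed over all the readings of maple. The share of target, the selectivity, is one over one plus that ratio, so the question is what the ratio does in delta and epsilon. Oak, summed alike, gives 0.179. But 6 isomer readings of scatter 1 percentage point each, on a target sum of 22.9 %, carry 0.107 on that ratio, so the gap of 0.0270 between the runs is smaller than the scatter.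

Protic impurity stands at 0.500 of the charge in maple, 0.760 in oak and 1.00 in delta and epsilon. In one extreme version the impurity merely takes starting material from both products alike, so the ratio stays at 0.152 and the share is 86.8 %. In the other the ratio grows in step with the impurity, so delta and epsilon reach 0.305 and a share of 76.7 %. From maple to oak the impurity grew by a factor 1.52, so the second version puts oak at 0.231, which lies 0.0520 above the 0.179 read, less than the scatter, so these readings do not separate the two versions; oak was also hotter than maple. Of the two runs, oak stands closer in impurity to delta and epsilon, so I commit to the oak ratio for both, a share of 84.8 % with no leader, and one scatter either way on that ratio gives a band from 77.8 % to 93.3 %.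

The forecast says all alike, with 81 % for delta and 80 % for epsilon: “The data show no clear temperature effect”.

The flask gives 93.1 % for delta and 77.6 % for epsilon, so delta leads by 16 points, and the two sit near the ends of my band, away from its middle.

    starting material ⇌ other conformer (K = 0.120, k = 0.00100 s⁻¹, Ea = 100 kJ mol⁻¹, ΔH = 22.0 kJ mol⁻¹)
    starting material + catalyst ⇌ catalyst + target (K = 0.640, k = 0.170 L mol⁻¹ s⁻¹, Ea = 54.0 kJ mol⁻¹, ΔH = −20.0 kJ mol⁻¹)
    catalyst + other conformer → catalyst + isomer of the product (k = 0.240 L mol⁻¹ s⁻¹, Ea = 78.0 kJ mol⁻¹)
    starting material + protic impurity → quenched substrate (k = 0.00370 L mol⁻¹ s⁻¹, Ea = 76.0 kJ mol⁻¹)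
    (constants at 90 °C)

Delta at 4.00 h holds 11.7 % target and 0.869 % isomer, 0.0740 isomer per target, less than the 0.152 read in maple. The same reckoning goes to a neighbour of delta charged with 4.00 equiv of protic impurity. The first version keeps that ratio and gives 93.1 %; the second multiplies it by 4.00 and gives 77.2 %. That neighbour holds 7.68 % target and 0.581 % isomer, 0.0757 isomer per target, and its share is 93.0 %.

(The numbers in the tables were generated by integration from invented constants, and the scatter is random.)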